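**Plan**
- The resorcinol ring is the aromatised form of a 5-alkylcyclohexane-1,3-dione. Oxygen sits on C1 and C3 and carbon only on C5, so the six ring carbons divide into a four-carbon alk-3-en-2-one (C2, C1, C6, C5) and a two-carbon malonate unit (C3, C4).
- Retrosynthetic cuts, in order: ring bonds C4–C5 (Michael) and C2–C3 (Claisen) together; then the enone C=C (the later ring bond C5–C6) by Wittig olefination; then bond C3–C4 of the heptadecan-2-one chain by acetoacetate alkylation.
- Forward, the C18 keto chain is built from 15-bromopentadecanoic acid and tert-butyl acetoacetate and its ketone is masked as a dioxolane (steps 1–3). The ester is then cut back to the aldehyde and olefinated to the enone (steps 4–5).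
- The only ring closes in step 6 by annulation with dimethyl malonate. It is aromatised in step 7, and the extra ester carbon and the ketal are removed in step 8.
- Stereochemistry: the target is achiral. The enone geometry and the two ring stereocentres of the annulation product are transient and need no control.

Key step: step 6

Remark: the SMILES is read as 17-(3,5-dihydroxyphenyl)heptadecan-2-one, with fifteen CH2 groups between the ring and the ketone carbon.

**Route**

Step 1
Reactants: 1 15-bromopentadecanoic acid
Product: 2 methyl 15-bromopentadecanoate
Conditions: MeOH, H2SO4 (cat.), reflux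
Reagents that add atoms: methanol, CO
Why: Fischer esterification in excess methanol masks the carboxyl group, which would otherwise consume base and act as a competing nucleophile in step 2, and the primary bromide is inert to these conditions.

Step 2
Reactants: 2 methyl 15-bromopentadecanoate; 3 tert-butyl acetoacetate (tert-butyl 3-oxobutanoate, 1.5 equiv)
Product: 4 1-tert-butyl 17-methyl 2-acetylheptadecanedioate (racemic)
Conditions: NaH (1.4 equiv), THF/DMF, 0 °C; then 2, 65 °C
Reagents that add atoms: none
Why: Acetoacetic ester alkylation, in which the sodium enolate of the β-keto ester displaces the unhindered primary bromide by SN2, the excess of 3 suppresses dialkylation, and the stabilised enolate does not attack the remote methyl ester.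

Step 3
Reactants: 4 1-tert-butyl 17-methyl 2-acetylheptadecanedioate
Product: 7 methyl 16-(2-methyl-1,3-dioxolan-2-yl)hexadecanoate, via β-keto acid 5 (not isolated), via methyl 17-oxooctadecanoate 6 (not isolated)
Conditions: TsOH·H2O (0.1 equiv), toluene, reflux; then HOCH2CH2OH (3 equiv), reflux, azeotropic removal of water
Reagents that add atoms: ethylene glycol, OCCO
Why: Catalytic acid ionises the tert-butyl ester (E1 loss of isobutene), the β-keto acid decarboxylates thermally through its cyclic transition state while the methyl ester is untouched, and the same acid then drives ketalisation of the methyl ketone with ethylene glycol; any 2-hydroxyethyl ester formed by ester exchange would be reduced to the same aldehyde in step 4.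

Step 4
Reactants: 7 methyl 16-(2-methyl-1,3-dioxolan-2-yl)hexadecanoate
Product: 8 16-(2-methyl-1,3-dioxolan-2-yl)hexadecanal
Conditions: i-Bu2AlH (1.1 equiv), CH2Cl2 (dilute), −78 °C; then MeOH, aq. KNaC4H4O6 (potassium sodium tartrate)
Reagents that add atoms: none
Why: Partial ester reduction with i-Bu2AlH, in which the tetrahedral aluminium hemiacetal persists at −78 °C and releases the aldehyde only on protic work-up, while the dioxolane is inert to the hydride at this temperature.

Step 5
Reactants: 8 16-(2-methyl-1,3-dioxolan-2-yl)hexadecanal; 9 1-(triphenylphosphoranylidene)propan-2-one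
Product: 10 (E)-19-(2-methyl-1,3-dioxolan-2-yl)nonadec-3-en-2-one
Conditions: toluene, 90 °C
Reagents that add atoms: none
Why: Wittig olefination with a ketone-stabilised ylide, which reacts only with the aldehyde and should give mainly the E-enone through the reversible oxaphosphetane pathway (the geometry is in any case lost in step 6).

Step 6
Reactants: 10 (E)-19-(2-methyl-1,3-dioxolan-2-yl)nonadec-3-en-2-one; 11 dimethyl malonate (1.2 equiv)
Product: 13 methyl 6-[15-(2-methyl-1,3-dioxolan-2-yl)pentadecyl]-2,4-dioxocyclohexane-1-carboxylate (racemic; diastereomers; keto–enol tautomers), via Michael adduct 12 (not isolated)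
Conditions: NaOMe (1.3 equiv), MeOH/THF, reflux; then 1 M HCl, 0 °C, to pH 3–4
Reagents that add atoms: none
Why: Methoxide deprotonates dimethyl malonate and the soft malonate anion adds 1,4 to the enone, joining the malonate carbon to the β-carbon (ring bond C1–C6 of 13, the later arene bond C4–C5) to give adduct 12. Proton exchange in methanol moves the enolate to the terminal methyl group of the ketone, and this enolate attacks one malonate ester carbonyl in a 6-exo-trig Claisen (Dieckmann-type) closure that forms the second ring bond (C2–C3) and expels methoxide; the enolate on the internal CH2 could only close a four-membered ring and is unproductive. The closest known reaction type is the tandem Michael–Claisen annulation of malonates with alk-3-en-2-ones to 6-alkyl-2,4-dioxocyclohexanecarboxylates. The two new ring stereocentres (C1 and C6) are epimerisable, should settle mainly trans under thermodynamic control, are racemic and are erased on aromatisation, so no stereocontrol is required. Conjugate rather than direct addition is secured by the stabilised nucleophile, the 1,3,5 pattern of the future arene follows from connectivity alone, and irreversible deprotonation of the acidic β-dicarbonyl product drives the reversible steps forward. The remote ketone cannot enter aldol or Claisen chemistry because it is held as the base-stable dioxolane, which also survives the brief cold acidification.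

Step 7
Reactants: 13 methyl 6-[15-(2-methyl-1,3-dioxolan-2-yl)pentadecyl]-2,4-dioxocyclohexane-1-carboxylate
Product: 15 methyl 2,4-dihydroxy-6-[15-(2-methyl-1,3-dioxolan-2-yl)pentadecyl]benzoate, via 3-bromo dione ester 14 (not isolated)
Conditions: Br2 (1.0 equiv), DMF, 0 °C → 80 °C; then aq. NaHCO3/Na2S2O3
Reagents that add atoms: none
Why: Bromination–dehydrobromination aromatisation known for 6-alkyl-2,4-dioxocyclohexanecarboxylates, in which the enolised β-dicarbonyl is brominated at C3 far faster than the ketal can react, HBr relocates bromine to an α′ position, and E1cB loss of HBr gives a dienone that tautomerises to the resorcylate; DMF buffers the HBr and the bicarbonate quench protects the dioxolane, and any ketal or ester lost here converges on the target in step 8.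

Step 8
Reactants: 15 methyl 2,4-dihydroxy-6-[15-(2-methyl-1,3-dioxolan-2-yl)pentadecyl]benzoate
Product: 18 17-(3,5-dihydroxyphenyl)heptadecan-2-one (Hansfordiol B), via resorcylic acid ketal 16 (not isolated), via resorcinol ketal 17 (not isolated)
Conditions: NaOH (5 equiv), H2O/MeOH, N2, reflux; then HCl to pH 1, THF, 50 °C
Reagents that add atoms: water, O
Why: Saponification of the salicylate-type ester gives the 6-alkyl-2,4-dihydroxybenzoate, which decarboxylates by ipso-protonation of the electron-rich ring (in the hot alkaline stage or at the latest on acidification), and the dilute acid then hydrolyses the dioxolane (acetal hydrolysis) to release the methyl ketone.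

**Compound list**

1 | 15-bromopentadecanoic acid | BrCCCCCCCCCCCCCCC(=O)O | starting material
2 | methyl 15-bromopentadecanoate | COC(=O)CCCCCCCCCCCCCCBr | intermediate
3 | tert-butyl acetoacetate | CC(=O)CC(=O)OC(C)(C)C | starting material
4 | 1-tert-butyl 17-methyl 2-acetylheptadecanedioate (racemic) | CC(=O)C(CCCCCCCCCCCCCCC(=O)OC)C(=O)OC(C)(C)C | intermediate
5 | 2-acetyl-17-methoxy-17-oxoheptadecanoic acid (racemic) | CC(=O)C(CCCCCCCCCCCCCCC(=O)OC)C(=O)O | intermediate (not isolated)
6 | methyl 17-oxooctadecanoate | CC(=O)CCCCCCCCCCCCCCCC(=O)OC | intermediate (not isolated)
7 | methyl 16-(2-methyl-1,3-dioxolan-2-yl)hexadecanoate | COC(=O)CCCCCCCCCCCCCCCC1(C)OCCO1 | intermediate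
8 | 16-(2-methyl-1,3-dioxolan-2-yl)hexadecanal | O=CCCCCCCCCCCCCCCCC1(C)OCCO1 | intermediate
9 | 1-(triphenylphosphoranylidene)propan-2-one | CC(=O)C=P(c1ccccc1)(c1ccccc1)c1ccccc1 | starting material
10 | (E)-19-(2-methyl-1,3-dioxolan-2-yl)nonadec-3-en-2-one | CC(=O)/C=C/CCCCCCCCCCCCCCCC1(C)OCCO1 | intermediate
11 | dimethyl malonate | COC(=O)CC(=O)OC | starting material
12 | dimethyl 2-[19-(2-methyl-1,3-dioxolan-2-yl)-2-oxononadecan-4-yl]propanedioate (racemic) | COC(=O)C(C(=O)OC)C(CC(C)=O)CCCCCCCCCCCCCCCC1(C)OCCO1 | intermediate (not isolated)
13 | methyl 6-[15-(2-methyl-1,3-dioxolan-2-yl)pentadecyl]-2,4-dioxocyclohexane-1-carboxylate (racemic, mixture of ring diastereomers and keto–enol tautomers) | COC(=O)C1C(CCCCCCCCCCCCCCCC2(C)OCCO2)CC(=O)CC1=O | intermediate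
14 | methyl 3-bromo-6-[15-(2-methyl-1,3-dioxolan-2-yl)pentadecyl]-2,4-dioxocyclohexane-1-carboxylate (mixture of stereoisomers) | COC(=O)C1C(CCCCCCCCCCCCCCCC2(C)OCCO2)CC(=O)C(Br)C1=O | intermediate (not isolated)
15 | methyl 2,4-dihydroxy-6-[15-(2-methyl-1,3-dioxolan-2-yl)pentadecyl]benzoate | COC(=O)c1c(O)cc(O)cc1CCCCCCCCCCCCCCCC2(C)OCCO2 | intermediate
16 | 2,4-dihydroxy-6-[15-(2-methyl-1,3-dioxolan-2-yl)pentadecyl]benzoic acid | OC(=O)c1c(O)cc(O)cc1CCCCCCCCCCCCCCCC2(C)OCCO2 | intermediate (not isolated)
17 | 5-[15-(2-methyl-1,3-dioxolan-2-yl)pentadecyl]benzene-1,3-diol | CC1(CCCCCCCCCCCCCCCc2cc(O)cc(O)c2)OCCO1 | intermediate (not isolated)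
18 | Hansfordiol B, 17-(3,5-dihydroxyphenyl)heptadecan-2-one (achiral) | CC(=O)CCCCCCCCCCCCCCCc1cc(O)cc(O)c1 | target

**Step count**

Total steps: 8. Longest linear sequence: 8 steps (1 → 18).

**Steps most likely to fail**

1. Step 7. Electrophilic bromine may be transferred to the newly formed electron-rich ring or to the enol ether in equilibrium with the ketal, and dehydrobromination may stall at a bromo dione. The fallback sets out from 13 and returns at 18 without any halogen. Compound 13 would be saponified and decarboxylated (NaOH, H2O/MeOH, reflux; then HCl, reflux, which also removes the dioxolane) to 5-(16-oxoheptadecyl)cyclohexane-1,3-dione F1. F1 would then be dehydrogenated over Pd/C in refluxing triethylene glycol dimethyl ether under a nitrogen sweep. This catalytic acceptorless dehydrogenation of a cyclohexane-1,3-dione to a resorcinol leaves the saturated methyl ketone untouched and gives 18 directly.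

2. Step 4. Over-reduction to the primary alcohol may occur, and the long-chain ester may precipitate at −78 °C so that control of the hydride stoichiometry is lost. The fallback sets out from 7 and returns at 8. The ester would be reduced completely with LiAlH4 in THF at 0 °C to 16-(2-methyl-1,3-dioxolan-2-yl)hexadecan-1-ol F2. F2 would then be oxidised under Parikh–Doering conditions (SO3·pyridine, DMSO, i-Pr2NEt, CH2Cl2, 0 °C to room temperature). Neither operation needs a cryogenic homogeneous solution, and neither endangers the ketal.

3. Step 8. Saponification of the hindered, phenoxide-deactivated ester may stall, and the liberated ketone may condense with the resorcinol ring under acid catalysis during the warm acidic stage. The fallback sets out from 15 and returns at 18, and separates the two events. The dioxolane would first be removed under mild conditions (pyridinium p-toluenesulfonate, wet acetone, 50 °C) to give methyl 2,4-dihydroxy-6-(16-oxoheptadecyl)benzoate F3. The ester would then be removed without hydroxide or mineral acid by Krapcho-type dealkoxycarbonylation (LiCl, wet DMSO, 150 °C), in which chloride attacks the ester methyl group and the resorcylate loses CO2.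

**Further compounds**

F1 | step 7 | 5-(16-oxoheptadecyl)cyclohexane-1,3-dione | CC(=O)CCCCCCCCCCCCCCCC1CC(=O)CC(=O)C1
F2 | step 4 | 16-(2-methyl-1,3-dioxolan-2-yl)hexadecan-1-ol | OCCCCCCCCCCCCCCCCC1(C)OCCO1
F3 | step 8 | methyl 2,4-dihydroxy-6-(16-oxoheptadecyl)benzoate | COC(=O)c1c(O)cc(O)cc1CCCCCCCCCCCCCCCC(C)=O
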